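The readings were generated by integration with constants of no real substance, noise included.

Count turnovers first: take the target on its plateau and divide it by the catalyst charged, both as shares of the substrate.

all flasks: gas phase 200 mM (held); free catalyst 1.2 mol%

| charge | substrate | remark | time |
|---|---|---|---|
| Wednesday's | 0.70 M | run made earlier |  |
| Thursday's | 1 M | run made earlier |  |
| flask | 1.4 M |  | 15 min |

| run | time / min | target / % |
|---|---|---|
| Wednesday's | 2.50 | 44.4 |
| Wednesday's | 5.00 | 44.1 |
| Wednesday's | 8.00 | 45.1 |
| Wednesday's | 10.0 | 45.8 |
| Wednesday's | 12.0 | 45.7 |
| Wednesday's | 15.0 | 44.7 |
| Thursday's | 1.00 | 32.8 |
| Thursday's | 3.00 | 47.9 |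
| Thursday's | 5.00 | 48.5 |
| Thursday's | 8.00 | 47.8 |
| Thursday's | 12.0 | 48.1 |
| Thursday's | 15.0 | 48.6 |

(standard deviation of a reading: 0.5 percentage points)

- at the start none of the gas phase is in solution

- how much target there is at 15 min, in percent of the substrate charged
- the change that raises the amount of target at 15 min, in percent of the substrate charged most ("none" if none brings more than 2 percentage points) (south / south-east / north / none)
- amount of target at 15 min, in percent of the substrate charged, after south-east

- south: doubling the saturation concentration of gas phase, all else as stated
- south-east: doubling the amount of free catalyst, all else as stated
- north: doubling the transfer coefficient of the gas phase, all else as stated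

Two chemists read these runs differently. Both see the target flat from 3.00 min on Thursday's run, at 48.2%, and flat on Wednesday's at 45.0%. Ben says the substrate has probably gone and the plateau is a share that climbs with c(substrate), so he expects the flask higher again.

Ada says a flat line shows that making has stopped, and that the catalyst may have stopped working with substrate still there. She divides and gets 37.5 on Wednesday's run and 40.2 on Thursday's. This turnover count, the turnover number of the trade, is the target on the plateau per catalyst charged, and it is her quantity. The plateaus differ by 3.2 percentage points against a scatter of 0.5 points, so the count drifts a little, and she carries Thursday's as the nearest.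

Ada's reckoning, which I would commit to, puts the flask at 48.2%. South-east gives 96.4% if the count holds, but both runs had one loading, so that figure is untested. Neither run varied the gas, so she ranks no change.

The forecast, Ben's number, gives 51%, above Ada's, picks south, and puts south-east at 52%, below hers, holding that “More catalyst only speeds a finished reaction unless selectivity depends on catalyst concentration”.

The flask gives 48.4% at 15 min, with 51.6% of the substrate left and 100% of the catalyst spent. South is best, with a gain of 30 points, and south-east reaches 63.5%.

    gas phase ⇌ dissolved gas, rate k1*(csat - [dissolved gas]) (kL = 0.0480 /s)
    substrate + dissolved gas + free catalyst → free catalyst + target (k = 29.0 /M²/s)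
    2 free catalyst ⇌ resting dimer, settled at all times (K = 20.0 /M)
    free catalyst → spent catalyst (k = 0.0330 /s)

Ada's count on this flask is 40.4, against 40.2 from Thursday's run. Ben's climb with c(substrate) has its region in the readings from Wednesday's to Thursday's run, 3.2 points; around this flask, with the loading and time held, the nearest amounts of substrate at which the answer has moved 5 points are 0.634 M and 2.64 M. South-east, though, gives a count of 26.5, lower than Thursday's. On a neighbour flask charged with 0.3 mol% of free catalyst, other charges as here, Thursday's count gives 12.1%. That neighbour ends at 15 min with 24.2% target, a count of 80.7, and 75.8% of its substrate left.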